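**Retrosynthetic overview**

- Enabling feature: the chromene C4 is benzylic to the trioxygenated ring (ortho to O1) and allylic to the C2=C3 enol ether, so it can be a stabilised cationic carbon. It is bonded to eudesmane C1, which lies 1,4 across ring A from the tertiary C4 carbinol, with the C5–C10 ring-fusion bond between them. This is the retron of an electrophile-triggered, water-terminated transannular cyclisation of a germacra-1(10),4-diene.
- Disconnections: pyran O1–C2 (phenol OH onto a phenyl alkyne); then eudesmane C1–chromene C4, C5–C10 and C4–OH together. This leads back to (+)-germacrene A and a 2-hydroxyaryl propargylic alcohol as cation precursor.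
- Ring order: the benzene rings are bought; the ten-membered ring comes from farnesyl diphosphate by enzymatic 1,10-cyclisation; in the key step it is folded into decalin rings A and B, and the pyran ring is closed last.
- The cation precursor comes from 3,4,5-trimethoxyphenol by O-methylation, formylation, chelation-controlled mono-demethylation and acetylide addition.

Key step: step 7

Assumption: recombinant (+)-germacrene A synthase of Cichorium intybus, made by standard expression in Escherichia coli, is treated as an available catalyst; its product is the 7R enantiomer needed here (the one that gives (−)-β-elemene on Cope rearrangement).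

Eudesmane numbering is used for the terpene part (C1 bears the chromene, C4 the OH, C7 the isopropenyl group, C10 the angular methyl).

**Step 1**
Reactants: 1 3,4,5-trimethoxyphenol
Product: 2 1,2,3,5-tetramethoxybenzene
Conditions: MeI, K2CO3, acetone, reflux
Reagents that add atoms: iodomethane CI
Why: Williamson ether synthesis of the phenoxide with a methyl halide; no stereocenter is formed.

**Step 2**
Reactants: 2 1,2,3,5-tetramethoxybenzene
Product: 4 2,3,4,6-tetramethoxybenzaldehyde, via iminium salt 3 (not isolated)
Conditions: POCl3, DMF, 0 to 60 °C; then aq. NaOAc, 23 °C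
Reagents that add atoms: N,N-dimethylformamide CN(C)C=O; water O
Why: Vilsmeier–Haack formylation at one of the two symmetry-equivalent free positions, each activated ortho, ortho and para by methoxy groups, so only one regioisomer can form.

**Step 3**
Reactants: 4 2,3,4,6-tetramethoxybenzaldehyde
Product: 6 2-hydroxy-3,4,6-trimethoxybenzaldehyde, via aryloxydichloroborane 5 (not isolated)
Conditions: BCl3 (1.1 equiv), CH2Cl2, −78 to 0 °C; then H2O
Reagents that add atoms: none
Why: chelation-controlled aryl methyl ether cleavage ortho to the carbonyl group, in which boron bridges the aldehyde oxygen and an ortho methoxy oxygen; of the two ortho ethers the one buttressed by the neighbouring 3-methoxy group is twisted out of conjugation, more basic and strain-relieved on cleavage, so it should be cut preferentially, by analogy with related 2,3,4-trioxygenated aryl carbonyl compounds.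

**Step 4**
Reactants: 6 2-hydroxy-3,4,6-trimethoxybenzaldehyde; 7 phenylacetylene
Product: 8 rac-2-(1-hydroxy-3-phenylprop-2-yn-1-yl)-3,5,6-trimethoxyphenol
Conditions: 7 (2.5 equiv), n-BuLi (2.4 equiv), THF, −78 °C; then 6, −78 to 0 °C; aq. NH4Cl, 0 °C
Reagents that add atoms: none
Why: 1,2-addition of lithium phenylacetylide to the aldehyde after the first equivalent has deprotonated the phenol; the carbinol center forms as a racemate, which is immaterial because it becomes a planar cationic carbon in step 7.

**Step 5**
Reactants: 9 (2E,6E)-farnesyl bromide
Product: 10 (2E,6E)-farnesyl diphosphate, tris(ammonium) salt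
Conditions: (n-Bu4N)3HP2O7 (2 equiv), MeCN, 23 °C; then Dowex 50WX8 (NH4+ form), aq. NH4HCO3/i-PrOH; lyophilise; cellulose chromatography
Reagents that add atoms: tris(tetrabutylammonium) hydrogen diphosphate CCCC[N+](CCCC)(CCCC)CCCC.CCCC[N+](CCCC)(CCCC)CCCC.CCCC[N+](CCCC)(CCCC)CCCC.OP(=O)([O-])OP(=O)([O-])[O-]; ammonium hydrogen carbonate [NH4+].OC([O-])=O
Why: SN2 displacement of the primary allylic bromide by hydrogen diphosphate, the standard entry to allylic diphosphates, followed by cation exchange to the ammonium salt accepted by the cyclase; both (E)-alkenes are untouched.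

**Step 6**
Reactants: 10 (2E,6E)-farnesyl diphosphate, tris(ammonium) salt
Product: 11 (+)-germacrene A
Conditions: recombinant (+)-germacrene A synthase (class-one sesquiterpene cyclase), MgCl2, HEPES buffer pH 7.5, dithiothreitol, pentane overlay, 30 °C; then neutral Al2O3, pentane, 4 °C
Reagents that add atoms: none
Why: this is the natural reaction of a class-one terpene cyclase (Mg2+-assisted ionisation of the allylic diphosphate, attack of the distal 10,11-alkene on C1 in farnesyl numbering to close the ten-membered ring, loss of a methyl proton to give the isopropenyl group), and the single stereocenter (C7, germacrane numbering) is set by the chiral active site, which presents one face of the distal alkene to the allyl cation.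

**Step 7**
Reactants: 11 (+)-germacrene A; 8 rac-2-(1-hydroxy-3-phenylprop-2-yn-1-yl)-3,5,6-trimethoxyphenol
Product: 14 (4S)-4-[(1S,4R,4aR,6R,8aS)-4-hydroxy-4,8a-dimethyl-6-(prop-1-en-2-yl)decahydronaphthalen-1-yl]-5,7,8-trimethoxy-2-phenyl-4H-chromene (target), via alkynyl o-quinone methide 12 (not isolated), via propargylic phenol 13 (not isolated)
Conditions: 8 (1.3 equiv, slow addition), 2,6-di-tert-butyl-4-methylpyridine (0.2 equiv), (CF3)2CHOH/H2O 19:1, 0 °C; then evaporate, CH2Cl2, Ph3PAuNTf2 (5 mol%), 23 °C
Reagents that add atoms: water O
Why: Proposed new method: in the buffered, strongly ionising medium 8 loses water to give the hydroxybenzylic propargylic cation (the protonated form of o-quinone methide 12); its benzylic carbon is attacked by C1 of the 1(10)-alkene of 11 from the outer face of the crossed chair–chair conformer while C5 of the 4-alkene bonds to C10 from the inner face and water caps the tertiary C4 cation from the outer face to give phenol 13, and after solvent exchange the monovalent gold catalyst activates the alkyne so that the phenol oxygen adds to the phenyl-bearing alkyne carbon and protodeauration releases 14. The closest known reaction types are the proton- and epoxide-triggered hydrative transannular cyclisation of germacra-1(10),4-dienes to eudesman-4α-ols, the biomimetic coupling of o-quinone methides with germacrene-type dienes (C–C bond formation followed by cationic cyclisation), the 1,4-addition of π-nucleophiles to alkynyl o-quinone methides, and the π-acid-catalysed cycloisomerisation of 2-(3-arylprop-2-ynyl)phenols to 2-aryl-4H-chromenes. Ring closures: the decalin by transannular C5–C10 bond formation (6-endo with respect to ring A, 6-exo with respect to ring B), then the pyran by 6-endo-dig hydroalkoxylation (O1–C2), which is the last ring formed. Stereocontrol: the existing C7 center selects the conformer with a pseudo-equatorial isopropenyl group, and anti addition across both (E)-alkenes of that conformer sets C1 (β, equatorial substituent), C10 (β-methyl), C5 (α-H) and C4 (α-OH, β-methyl); the chromene C4 center is set in an open transition state in which the bulky 2,6-disubstituted aryl group lies anti to C10, the slim alkynyl group sits between H1 and C10 and the hydrogen points into the crowded C2/C10 sector. Selectivity needed: C-alkylation at C1 rather than protonation of the diene (the hindered pyridine removes strong acid and the trioxygenated cation forms without it); attack on the 1(10)-alkene rather than the 4-alkene or the isopropenyl group (only attack at C1 is assisted by transannular participation); carbon rather than phenol-oxygen capture of the C10 cation (the oxygen is a neutral, hydrogen-bonded phenol while the 4,5-π bond is pre-aligned); and 6-endo rather than 5-exo attack on the alkyne (the phenyl group stabilises positive charge at the distal carbon).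

**Compound list**

1 | 3,4,5-trimethoxyphenol | COc1cc(O)cc(OC)c1OC | starting material
2 | 1,2,3,5-tetramethoxybenzene | COc1cc(OC)cc(OC)c1OC | intermediate
3 | N,N-dimethyl-1-(2,3,4,6-tetramethoxyphenyl)methaniminium dichlorophosphate (not isolated) | C[N+](C)=Cc1c(OC)cc(OC)c(OC)c1OC.[O-]P(=O)(Cl)Cl | intermediate
4 | 2,3,4,6-tetramethoxybenzaldehyde | O=Cc1c(OC)cc(OC)c(OC)c1OC | intermediate
5 | dichloro(2-formyl-3,5,6-trimethoxyphenoxy)borane (not isolated) | ClB(Cl)Oc1c(C=O)c(OC)cc(OC)c1OC | intermediate
6 | 2-hydroxy-3,4,6-trimethoxybenzaldehyde | O=Cc1c(O)c(OC)c(OC)cc1OC | intermediate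
7 | phenylacetylene | C#Cc1ccccc1 | starting material
8 | rac-2-(1-hydroxy-3-phenylprop-2-yn-1-yl)-3,5,6-trimethoxyphenol | OC(C#Cc1ccccc1)c1c(O)c(OC)c(OC)cc1OC | intermediate
9 | (2E,6E)-farnesyl bromide [(2E,6E)-1-bromo-3,7,11-trimethyldodeca-2,6,10-triene] | CC(C)=CCC/C(C)=C/CC/C(C)=C/CBr | starting material
10 | (2E,6E)-farnesyl diphosphate, tris(ammonium) salt | CC(C)=CCC/C(C)=C/CC/C(C)=C/COP(=O)([O-])OP(=O)([O-])[O-].[NH4+].[NH4+].[NH4+] | intermediate
11 | (+)-germacrene A [(1E,5E,8R)-1,5-dimethyl-8-(prop-1-en-2-yl)cyclodeca-1,5-diene; germacrane numbering 1(10)E,4E,7R] | C=C(C)[C@@H]1CC/C(C)=C/CC/C(C)=C/C1 | intermediate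
12 | 2,3,5-trimethoxy-6-(3-phenylprop-2-yn-1-ylidene)cyclohexa-2,4-dien-1-one (alkynyl o-quinone methide, not isolated) | O=C1C(=CC#Cc2ccccc2)C(OC)=CC(OC)=C1OC | intermediate
13 | 2-{(1S)-1-[(1S,4R,4aR,6R,8aS)-4-hydroxy-4,8a-dimethyl-6-(prop-1-en-2-yl)decahydronaphthalen-1-yl]-3-phenylprop-2-yn-1-yl}-3,5,6-trimethoxyphenol (eudesmane 1β-substituent, 4α-OH, 5α-H, 7β-isopropenyl, 10β-methyl; not isolated) | C=C(C)[C@@H]1CC[C@]2(C)[C@@H](C1)[C@](C)(O)CC[C@H]2[C@@H](C#Cc1ccccc1)c1c(O)c(OC)c(OC)cc1OC | intermediate
14 | (4S)-4-[(1S,4R,4aR,6R,8aS)-4-hydroxy-4,8a-dimethyl-6-(prop-1-en-2-yl)decahydronaphthalen-1-yl]-5,7,8-trimethoxy-2-phenyl-4H-chromene | C=C(C)[C@@H]1CC[C@]2(C)[C@@H](C1)[C@](C)(O)CC[C@H]2[C@H]1C=C(c2ccccc2)Oc2c(OC)c(OC)cc(OC)c21 | target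

**Step count**

Total: 7 steps. Longest linear sequence: 5 steps (steps 1, 2, 3, 4, 7); the terpene branch (steps 5, 6) joins in step 7.

**Steps most likely to fail**

1. Step 7 (bears the label).
   - What may go wrong: protonation of the diene by the medium and cyclisation to selinane olefins or alcohols before C-alkylation; collapse of the C10 cation onto the phenol oxygen (a formal hetero-Diels–Alder path) instead of transannular closure; loss of a proton from the C4 cation instead of hydration; self-alkylation of the free aromatic position of the cation precursor; poor facial selectivity at the chromene C4.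
   - Fallback (known chemistry, pyran still closed last): it sets out from 11 and 6 and comes back at 14.
     - 11 is epoxidised at the more nucleophilic 1(10)-alkene (mCPBA, CH2Cl2/aq. NaHCO3, −20 °C) to 1β,10α-epoxygermacra-4,11-diene F1.
     - Acid-catalysed transannular epoxide opening in aqueous acetone (TsOH cat., 0 °C) should give eudesm-11-ene-1β,4α-diol F2, with the same C5–C10 and C4–OH stereochemical course as in step 7.
     - Dess–Martin oxidation of the secondary alcohol gives 4α-hydroxyeudesm-11-en-1-one F3.
     - Wittig methoxymethylenation (Ph3P=CHOMe, THF) gives 1-(methoxymethylidene)eudesm-11-en-4α-ol F4.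
     - Mild hydrolysis (aq. oxalic acid, THF) and base equilibration (K2CO3, MeOH) should give the equatorial aldehyde 4α-hydroxyeudesm-11-ene-1β-carbaldehyde F5.
     - Horner–Wadsworth–Emmons olefination with diethyl (2-oxo-2-phenylethyl)phosphonate (LiCl, i-Pr2NEt, MeCN) gives (E)-3-(4α-hydroxyeudesm-11-en-1β-yl)-1-phenylprop-2-en-1-one F6.
     - In parallel 6 is decarbonylated (Pd(OAc)2 cat., cyclohexane, 130 °C) to 2,3,5-trimethoxyphenol F7.
     - Brønsted-acid-catalysed Friedel–Crafts conjugate addition of F7 through its free ortho position to F6 ((PhO)2PO2H cat., toluene, 4 Å molecular sieves, 50 °C), followed in the same flask by hemiketalisation and dehydration of the keto phenol, gives 14. Only the ortho adduct can cyclise. The chromene C4 configuration is expected from aryl attack anti to C10 on the enone conformer in which H1 eclipses the alkene.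

2. Step 6.
   - What may go wrong: Cope rearrangement of the product to β-elemene on warming, acid-induced cyclisation on the adsorbent, and loss of the volatile hydrocarbon on evaporation.
   - Fallback: it sets out from 10 and comes back at 11. The enzymatic cyclisation is run as before, but the pentane extract is not chromatographed. It is shaken with aqueous-ethanolic AgNO3 at 0 °C so that the diene crystallises as (+)-germacrene A–silver nitrate adduct F8, a classical way of isolating (E,E)-cyclodeca-1,5-dienes. The adduct is stored cold, and 11 is released with aqueous NaCl/pentane at 0 °C immediately before step 7.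

3. Step 4.
   - What may go wrong: ionisation of the very electron-rich o-hydroxybenzylic propargylic alcohol during work-up or chromatography and self-condensation through the o-quinone methide; sluggish addition to the phenoxide-deactivated aldehyde.
   - Fallback: it sets out from 6 and comes back at 8. The phenol is masked first: allylation (allyl bromide, K2CO3, DMF) gives 2-(allyloxy)-3,4,6-trimethoxybenzaldehyde F9, whose aldehyde is no longer deactivated. Addition of lithium phenylacetylide gives the storable ether rac-1-[2-(allyloxy)-3,4,6-trimethoxyphenyl]-3-phenylprop-2-yn-1-ol F10, which cannot form an o-quinone methide. The allyl group is removed under neutral Tsuji–Trost conditions (Pd(PPh3)4 cat., morpholine, THF, 23 °C) immediately before step 7, and crude 8 is used at once.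

**Further compounds**

F1 | step 7 | 1β,10α-epoxygermacra-4,11-diene (germacrene A 1,10-epoxide) | C=C(C)[C@@H]1CC[C@@]2(C)O[C@@H]2CC/C(C)=C/C1
F2 | step 7 | eudesm-11-ene-1β,4α-diol | C=C(C)[C@@H]1CC[C@]2(C)[C@@H](C1)[C@](C)(O)CC[C@H]2O
F3 | step 7 | 4α-hydroxyeudesm-11-en-1-one | C=C(C)[C@@H]1CC[C@]2(C)[C@@H](C1)[C@](C)(O)CCC2=O
F4 | step 7 | 1-(methoxymethylidene)eudesm-11-en-4α-ol (E/Z mixture) | C=C(C)[C@@H]1CC[C@]2(C)[C@@H](C1)[C@](C)(O)CCC2=COC
F5 | step 7 | 4α-hydroxyeudesm-11-ene-1β-carbaldehyde | C=C(C)[C@@H]1CC[C@]2(C)[C@@H](C1)[C@](C)(O)CC[C@H]2C=O
F6 | step 7 | (E)-3-(4α-hydroxyeudesm-11-en-1β-yl)-1-phenylprop-2-en-1-one | C=C(C)[C@@H]1CC[C@]2(C)[C@@H](C1)[C@](C)(O)CC[C@H]2/C=C/C(=O)c1ccccc1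
F7 | step 7 | 2,3,5-trimethoxyphenol | COc1cc(O)c(OC)c(OC)c1
F8 | step 6 | (+)-germacrene A–silver nitrate adduct (1:1) | C=C(C)[C@@H]1CC/C(C)=C/CC/C(C)=C/C1.[Ag+].[O-][N+](=O)[O-]
F9 | step 4 | 2-(allyloxy)-3,4,6-trimethoxybenzaldehyde | C=CCOc1c(C=O)c(OC)cc(OC)c1OC
F10 | step 4 | rac-1-[2-(allyloxy)-3,4,6-trimethoxyphenyl]-3-phenylprop-2-yn-1-ol | C=CCOc1c(C(O)C#Cc2ccccc2)c(OC)cc(OC)c1OC
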